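**The decision.** Which way of charging 0.50 M of Sbt and 0.350 M of Rea should go on the bench next, and is a feed worth the trouble?

| flask | Sbt | Rea | remark | time |
|---|---|---|---|---|
| Saturday's | 0.50 M | 0.35 M | run made earlier |  |
| Thursday's | 0.70 M | 0.35 M | run made earlier |  |
| Tuesday's | 1.1 M | 0.35 M | run made earlier |  |
| epsilon | 0.50 M (fed, over 15 s) | 0.350 M | all else is in the flask from the start; the feed brings no volume worth counting | 12 min |
| delta | 0.50 M (fed, over 2.5 min) | 0.350 M | all else is in the flask from the start; the feed brings no volume worth counting | 12 min |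
| gamma | 0.50 M | 0.350 M | everything together at the start | 12 min |
| beta | 0.50 M | 0.350 M (fed, over 2.5 min) | all else is in the flask from the start; the feed brings no volume worth counting | 12 min |

| run | time / min | Tgt2 / % | Sbt / % |
|---|---|---|---|
| Saturday's | 3.00 | 43 | 17 |
| Saturday's | 6.00 | 55 | 6 |
| Saturday's | 10.0 | 59 | 0 |
| Saturday's | 12.0 | 57 | 0 |
| Thursday's | 1.50 | 23 | 41 |
| Thursday's | 4.00 | 40 | 13 |
| Thursday's | 8.00 | 43 | 4 |
| Thursday's | 12.0 | 42 | 0 |
| Tuesday's | 3.00 | 24 | 16 |
| Tuesday's | 6.00 | 24 | 1 |
| Tuesday's | 10.0 | 27 | 2 |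
| Tuesday's | 12.0 | 24 | 0 |

(each reading ± 1.5 percentage points)

- the earlier runs were read with a standard deviation of 1.5 percentage points

1. the flask that comes out highest in amount of Tgt2, in percent of the Sbt charged, or "all alike" when all lie within 1.5 percentage points (epsilon / delta / gamma / beta / all alike)
2. Tgt2 at the end, in percent of the Sbt charged, epsilon
3. Tgt2 at the end, in percent of the Sbt charged, delta
4. Tgt2 at the end, in percent of the Sbt charged, gamma
5. Tgt2 at the end, in percent of the Sbt charged, beta

**My reckoning.** I wrote the balance of Rea, the limiting reagent here, charged at less than Sbt: taking one Rea per Tgt2, the Rea ceiling on Tgt2 is 70.0 % of the Sbt charged, in epsilon, delta, gamma and beta alike. At 12.0 min the earlier runs held, per Rea charged, 0.814 on Saturday, 0.840 on Thursday and 0.754 on Tuesday, with a mean of 0.803, which I call the capture c, the Tgt2 formed per Rea charged. Sbt had gone up to about twice its level between Saturday's and Tuesday's runs, yet c moved by 0.0600 against a scatter of 0.0471 on Tuesday's reading, so I saw no gain from holding Sbt down. Multiplying c by the ceiling gave me 56.2 %, my figure for gamma and, with no fed run read, for the fed flasks too.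

**The forecast.** It named delta highest, with 63 % there, 58.5 % for epsilon and 58 % for gamma, and put beta at 42 %, since a slow Rea feed “starves the main path”. These ask c of 0.900 in delta and 0.600 in beta, so it differs from my reckoning in opposite directions. I therefore kept the charges and ran the flasks as listed, with delta and beta as the two to watch.

**The flasks.** Epsilon gave 56.3 %, delta 50.0 %, gamma 57.1 % and beta 63.3 %, so beta came out highest, still under its ceiling. Capture was 0.905 in beta and 0.714 in delta.

    Sbt → Imd (k = 0.00930 s⁻¹)
    Rea → Imd2 (k = 0.0820 s⁻¹)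
    Imd + Imd2 → Tgt2 (k = 0.0500 M⁻¹ s⁻¹)
    2 Imd2 → Tgt (k = 0.00390 M⁻¹ s⁻¹)
    Sbt + Tgt2 → Sdp (k = 0.00170 M⁻¹ s⁻¹)

**The neighbour.** A neighbour of beta, charged with 0.21 M of Rea, has a ceiling of 42.0 %, and beta's capture gives 38.0 % there; the flask held 39.5 % of Tgt2 at 12.0 min.

The earlier runs and the new flask were generated by integration for substances that don't exist, noise included.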